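Plan the flask by asking which form of the catalyst waits longest at the moment in question.

    starting material + free catalyst → catalyst intermediate A (k1 = 52 M⁻¹ s⁻¹)
    partner + catalyst intermediate A ⇌ catalyst intermediate B (K2 = 18 M⁻¹, k2 = 110 M⁻¹ s⁻¹)
    catalyst intermediate B → catalyst intermediate C (k3 = 14 s⁻¹)
    catalyst intermediate C → free catalyst + product (k4 = 81 s⁻¹)
    partner → decomposed reagent (k5 = 0.0066 s⁻¹)

starting material 0.10 M; partner 0.0600 M; free catalyst 0.20 mM

- the form that holds most of the catalyst when 30% of the starting material are converted (catalyst intermediate B / catalyst intermediate A / catalyst intermediate C / free catalyst)
- its share of the catalyst then
- apparent order in free catalyst when 30% of the starting material are converted (percent change of the rate of making product for one percent more free catalyst charged)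

The catalyst in this flask went round a cycle, and I took each form's share to follow the time one catalyst waits in that form per turn. The form with the longest wait is the resting state. At the conversion asked about, starting material stood at 70.0% of its charge, so I reckoned the wait on free catalyst at 0.275 s. Catalyst intermediate B falls back at 6.11 s⁻¹ and goes on at 14 s⁻¹, so one passage costs 1.44 tries, and the wait on catalyst intermediate A is that number over the capture rate by partner. Catalyst intermediates B and C together wait 0.0838 s, less than free catalyst.

Setting the two long waits equal gave 79.2%. I call this the crossing partner: the fraction of its charge at which catalyst intermediate A and free catalyst wait equally long. Below it, their ratio is the crossing over the partner fraction.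

Taking off what coupling uses gave 50.0% of the partner charge, below the crossing, which makes the ratio 1.58. But I reckoned the cycle time, the sum of the waits, at 0.494 s at the start, so coupling took 0.00675 s⁻¹ of the partner charge against 0.0066 s⁻¹ for decay. My reckoning stopped there: catalyst intermediate A at rest, its ratio higher still, and an order above one, since more catalyst reaches the same conversion with more partner left.

The forecast gave catalyst intermediate A, 83% and an order of 3.1, noting that “Partner decay rivals turnover”.

In this flask the conversion came at 2.12 min. Then catalyst intermediate A held 82.7%, free catalyst held 13.2%, and the order was 3.1, so the forecast held on each.

Through the crossing, those shares read the partner in this flask at 12.7% of its charge, which gives a cycle time of 2.08 s. In the second flask, the same run with the decay step taken away, I reckoned partner at 50.0%, and the crossing gives a cycle time of 0.794 s, a rate 2.62 times as high. The simulated run gave 2.63 times the rate through the loss of that step, and its order in free catalyst fell to 1.0.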